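**Strategy**

Everything rests on disconnecting the bond between the carbonyl carbon C4 and C3 of the pyranone ring (ring C). Because C4(=O) is separated from the aryl- and O1-bearing C2 only by the C3 methylene, C4–C3H2–C2H is the retron of an alkene hydroacylation. The precursor is therefore an achiral ring A salicylaldehyde whose phenol oxygen carries a 1-arylvinyl group (C2=C3). One rhodium-catalysed step adds the formyl C–H across this enol ether: it forms C4–C3, closes ring C and sets C2. The 3-methoxy group follows by oxidation of the C3=C4 silyl enol ether anti to the C2 aryl group and O-methylation; deprotection ends the route.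

Key step: step 6

In step 6 whichever ligand antipode delivers the (2S) ketone 11 is used. The descriptors (2S) in 11 and 12 and (2R) in 13 to 16 denote the same spatial arrangement at C2, because the oxygen at C3 changes the priorities. Flavonoid numbering is used (O1, C2, C3, C4, C4a to C8a; ring B primed).

**Route**

Step 1
Reactants: 1 3,4,5-trimethoxyphenol; 2 paraformaldehyde
Product: 3 6-hydroxy-2,3,4-trimethoxybenzaldehyde
Conditions: MgCl2, Et3N, MeCN, reflux; then 1 M HCl
Reagents that add atoms: none
Why: Casnati–Skattebøl ortho-formylation of the MgCl2/Et3N-derived aryloxide; the two ortho positions are equivalent and the para position is blocked, so a single aldehyde should form.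

Step 2
Reactants: 4 4-(benzyloxy)-3-methoxyphenol; 5 benzyl bromide
Product: 6 1,4-bis(benzyloxy)-2-methoxybenzene
Conditions: K2CO3, DMF, 60 °C
Reagents that add atoms: none
Why: Williamson ether synthesis on the single free phenol with one equivalent of benzyl bromide; the existing benzyl and methyl ethers are inert to the carbonate base.

Step 3
Reactants: 6 1,4-bis(benzyloxy)-2-methoxybenzene; 7 acetic anhydride
Product: 8 1-[2,5-bis(benzyloxy)-4-methoxyphenyl]ethan-1-one
Conditions: Sc(OTf)3 (10 mol%), MeNO2, 50 °C
Reagents that add atoms: none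
Why: Friedel–Crafts acylation at the position para to the methoxy group and ortho to a benzyloxy group, the usual site in 1,2,4-trialkoxybenzenes; the catalytic mild Lewis acid should spare the benzyl ethers.

Step 4
Reactants: 8 1-[2,5-bis(benzyloxy)-4-methoxyphenyl]ethan-1-one
Product: 9 1-[2,5-bis(benzyloxy)-4-methoxyphenyl]ethenyl trifluoromethanesulfonate
Conditions: KN(SiMe3)2, PhNTf2, THF, −78 °C
Reagents that add atoms: N-phenylbis(trifluoromethanesulfonimide), O=S(=O)(N(c1ccccc1)S(=O)(=O)C(F)(F)F)C(F)(F)F
Why: Enol triflate formation by O-sulfonylation of the potassium enolate; the methyl ketone has only one enolisable position.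

Step 5
Reactants: 3 6-hydroxy-2,3,4-trimethoxybenzaldehyde; 9 1-[2,5-bis(benzyloxy)-4-methoxyphenyl]ethenyl trifluoromethanesulfonate
Product: 10 6-({1-[2,5-bis(benzyloxy)-4-methoxyphenyl]ethenyl}oxy)-2,3,4-trimethoxybenzaldehyde
Conditions: Pd2(dba)3 (2.5 mol%), tBuXPhos (6 mol%), K3PO4, toluene, 80 °C; chromatography on Et3N-deactivated silica
Reagents that add atoms: none
Why: Palladium-catalysed C–O cross-coupling of an enol triflate with a phenol (Buchwald–Hartwig-type etherification): zerovalent palladium adds into the vinyl C–OTf bond, the phenoxide exchanges for triflate and reductive elimination gives the aryl vinyl ether.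

Step 6
Reactants: 10 6-({1-[2,5-bis(benzyloxy)-4-methoxyphenyl]ethenyl}oxy)-2,3,4-trimethoxybenzaldehyde
Product: 11 (2S)-2-[2,5-bis(benzyloxy)-4-methoxyphenyl]-5,6,7-trimethoxy-2,3-dihydro-4H-chromen-4-one
Conditions: [Rh(cod)Cl]2 (2.5 mol%), DTBM-SEGPHOS (5.5 mol%, the antipode that gives 11), AgBF4 (5 mol%), 1,4-dioxane, 60 °C
Reagents that add atoms: none
Why: Proposed new method: the cationic bisphosphine complex of monovalent rhodium, held by the two ortho ether oxygens of ring A, adds oxidatively into the formyl C–H bond; the tethered enol ether then inserts into Rh–H with hydride going to the oxygen- and aryl-bearing C2, and C–C reductive elimination from the seven-membered acyl–alkyl rhodacycle of trivalent rhodium forms C4–C3. The closest known reaction type is the rhodium-catalysed enantioselective intramolecular hydroacylation of 1,1-disubstituted alkenes, which turns 2-(1-arylvinyl)benzaldehydes into 3-arylindanones and ortho-(2-substituted allyl)benzaldehydes into 3-substituted tetralones; new here are the oxygen atom in the tether (an aryl vinyl ether) and the chroman-4-one product. Ring C closes in a formal 6-endo-trig mode with respect to the C2=C3 double bond. The C2 stereocentre is created in the hydride insertion, where the chiral bisphosphine selects one face of the prochiral alkene. The step needs acyl transfer to the terminal carbon C3 and not to C2, and hydroacylation ahead of decarbonylation: the first is secured by the 1,1-disubstitution, since the other mode would demand a tertiary alkyl–rhodium bond and a quaternary centre, the second by ether chelation of the acyl hydride and by the absence of allylic hydrogen atoms, which excludes alkene isomerisation.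

Step 7
Reactants: 11 (2S)-2-[2,5-bis(benzyloxy)-4-methoxyphenyl]-5,6,7-trimethoxy-2,3-dihydro-4H-chromen-4-one
Product: 14 (2R,3R)-2-[2,5-bis(benzyloxy)-4-methoxyphenyl]-3-hydroxy-5,6,7-trimethoxy-2,3-dihydro-4H-chromen-4-one, via silyl enol ether 12 (not isolated), via silyloxy ketone 13 (not isolated)
Conditions: Me3SiOTf, Et3N, CH2Cl2, 0 °C; then dimethyldioxirane, acetone, −30 °C; then aq. citric acid, MeOH
Reagents that add atoms: trimethylsilyl trifluoromethanesulfonate, C[Si](C)(C)OS(=O)(=O)C(F)(F)F; dimethyldioxirane, CC1(C)OO1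
Why: Rubottom oxidation: soft enolisation avoids the ring-opening enolate, dimethyldioxirane should epoxidise the C3=C4 enol ether on the face anti to the C2 aryl group, and silyl migration followed by acid gives the 2,3-trans ketol, so C3 is set by the C2 centre.

Step 8
Reactants: 14 (2R,3R)-2-[2,5-bis(benzyloxy)-4-methoxyphenyl]-3-hydroxy-5,6,7-trimethoxy-2,3-dihydro-4H-chromen-4-one
Product: 15 (2R,3R)-2-[2,5-bis(benzyloxy)-4-methoxyphenyl]-3,5,6,7-tetramethoxy-2,3-dihydro-4H-chromen-4-one
Conditions: MeOTf, 2,6-di-tert-butyl-4-methylpyridine, CH2Cl2, 25 °C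
Reagents that add atoms: methyl trifluoromethanesulfonate, COS(=O)(=O)C(F)(F)F
Why: O-methylation of the secondary alcohol with methyl triflate and a hindered non-nucleophilic base; no enolate is formed, so C2 and C3 should stay untouched.

Step 9
Reactants: 15 (2R,3R)-2-[2,5-bis(benzyloxy)-4-methoxyphenyl]-3,5,6,7-tetramethoxy-2,3-dihydro-4H-chromen-4-one
Product: 16 (2R,3R)-2-(2,5-dihydroxy-4-methoxyphenyl)-5-hydroxy-3,6,7-trimethoxy-2,3-dihydro-4H-chromen-4-one (CNP0257825.1)
Conditions: BCl3, C6HMe5, CH2Cl2, −78 °C to 0 °C; then H2O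
Reagents that add atoms: none
Why: BCl3 ether cleavage: the benzyl groups are transferred to pentamethylbenzene at low temperature, and chelation of boron by the C4 carbonyl should activate only the peri 5-methoxy group for demethylation.

**Compound list**

1 | 3,4,5-trimethoxyphenol | COc1cc(O)cc(OC)c1OC | starting material
2 | paraformaldehyde (formaldehyde source) | C=O | starting material
3 | 6-hydroxy-2,3,4-trimethoxybenzaldehyde | O=Cc1c(O)cc(OC)c(OC)c1OC | intermediate
4 | 4-(benzyloxy)-3-methoxyphenol | COc1cc(O)ccc1OCc1ccccc1 | starting material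
5 | benzyl bromide | BrCc1ccccc1 | starting material
6 | 1,4-bis(benzyloxy)-2-methoxybenzene | COc1cc(OCc2ccccc2)ccc1OCc1ccccc1 | intermediate
7 | acetic anhydride | CC(=O)OC(C)=O | starting material
8 | 1-[2,5-bis(benzyloxy)-4-methoxyphenyl]ethan-1-one | COc1cc(OCc2ccccc2)c(C(C)=O)cc1OCc1ccccc1 | intermediate
9 | 1-[2,5-bis(benzyloxy)-4-methoxyphenyl]ethenyl trifluoromethanesulfonate | COc1cc(OCc2ccccc2)c(C(=C)OS(=O)(=O)C(F)(F)F)cc1OCc1ccccc1 | intermediate
10 | 6-({1-[2,5-bis(benzyloxy)-4-methoxyphenyl]ethenyl}oxy)-2,3,4-trimethoxybenzaldehyde | O=Cc1c(OC(=C)c2cc(OCc3ccccc3)c(OC)cc2OCc2ccccc2)cc(OC)c(OC)c1OC | intermediate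
11 | (2S)-2-[2,5-bis(benzyloxy)-4-methoxyphenyl]-5,6,7-trimethoxy-2,3-dihydro-4H-chromen-4-one | COc1cc(OCc2ccccc2)c([C@H]3Oc4cc(OC)c(OC)c(OC)c4C(=O)C3)cc1OCc1ccccc1 | intermediate
12 | (2S)-2-[2,5-bis(benzyloxy)-4-methoxyphenyl]-5,6,7-trimethoxy-4-[(trimethylsilyl)oxy]-2H-chromene (silyl enol ether, not isolated) | COc1cc(OCc2ccccc2)c([C@H]3Oc4cc(OC)c(OC)c(OC)c4C(O[Si](C)(C)C)=C3)cc1OCc1ccccc1 | intermediate
13 | (2R,3R)-2-[2,5-bis(benzyloxy)-4-methoxyphenyl]-5,6,7-trimethoxy-3-[(trimethylsilyl)oxy]-2,3-dihydro-4H-chromen-4-one (silyloxy ketone, not isolated) | COc1cc(OCc2ccccc2)c([C@H]3Oc4cc(OC)c(OC)c(OC)c4C(=O)[C@@H]3O[Si](C)(C)C)cc1OCc1ccccc1 | intermediate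
14 | (2R,3R)-2-[2,5-bis(benzyloxy)-4-methoxyphenyl]-3-hydroxy-5,6,7-trimethoxy-2,3-dihydro-4H-chromen-4-one | COc1cc(OCc2ccccc2)c([C@H]3Oc4cc(OC)c(OC)c(OC)c4C(=O)[C@@H]3O)cc1OCc1ccccc1 | intermediate
15 | (2R,3R)-2-[2,5-bis(benzyloxy)-4-methoxyphenyl]-3,5,6,7-tetramethoxy-2,3-dihydro-4H-chromen-4-one | COc1cc(OCc2ccccc2)c([C@H]3Oc4cc(OC)c(OC)c(OC)c4C(=O)[C@@H]3OC)cc1OCc1ccccc1 | intermediate
16 | (2R,3R)-2-(2,5-dihydroxy-4-methoxyphenyl)-5-hydroxy-3,6,7-trimethoxy-2,3-dihydro-4H-chromen-4-one (CNP0257825.1) | COc1cc(O)c([C@H]2Oc3cc(OC)c(OC)c(O)c3C(=O)[C@@H]2OC)cc1O | target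

**Step count and risks**

Total step count: 9. Longest linear sequence: 8 steps (steps 2 to 9, from 4).

The three steps most likely to fail:

Step 6 (Proposed new method). The hydride may insert in the opposite sense so that the acyl group goes to C2. The hindered, electron-rich acyl hydride may lose carbon monoxide. The Lewis-acidic cation may hydrolyse the enol ether, or the ligand may discriminate the alkene faces poorly. The fallback uses known chemistry and sets out from 10. A thiol-catalysed radical chain (tert-dodecanethiol, azobisisobutyronitrile, 1,4-dioxane, 80 °C) should make the acyl radical add 6-endo to the terminal carbon of the enol ether, and the C2 radical then takes a hydrogen atom from the thiol. This should give racemic 2-[2,5-bis(benzyloxy)-4-methoxyphenyl]-5,6,7-trimethoxy-2,3-dihydro-4H-chromen-4-one F1. A kinetic resolution by asymmetric transfer hydrogenation follows (RuCl(p-cymene)[(R,R)-TsDPEN] or its antipode, whichever consumes the (2R) ketone faster, HCO2H/Et3N). It should reduce the unwanted enantiomer to (2R,4R)-2-[2,5-bis(benzyloxy)-4-methoxyphenyl]-5,6,7-trimethoxy-3,4-dihydro-2H-chromen-4-ol F2 and leave the (2S) ketone, so the fallback comes back to the route at 11.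

Step 5. Reductive elimination of the C–O bond may be slow with the chelating, electron-poor salicylaldehyde phenoxide. The triflyl group may be transferred from 9 to the phenoxide, or base may eliminate 9 to the alkyne. The fallback sets out from 9 and makes that elimination deliberate (KOtBu, THF, 0 °C), giving 1,4-bis(benzyloxy)-2-ethynyl-5-methoxybenzene F3. Phenol 3 is then added across the alkyne in the Markovnikov sense with a catalyst of monovalent gold (AuCl(IPr)/AgOTf, IPr = 1,3-bis(2,6-diisopropylphenyl)imidazol-2-ylidene, toluene, 60 °C). The electron-rich aryl group should direct the oxygen to the internal carbon, and the fallback comes back to the route at 10.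

Step 9. BCl3 may also cleave the aliphatic 3-methoxy group or the 6-methoxy group. The Lewis acid may open the C2–O1 bond next to the electron-rich ring B and erode the configuration, or the hydroquinone may oxidise during work-up. The fallback sets out from 15 and separates the two tasks. Neutral hydrogenolysis (H2, Pd/C, EtOAc) should give (2R,3R)-2-(2,5-dihydroxy-4-methoxyphenyl)-3,5,6,7-tetramethoxy-2,3-dihydro-4H-chromen-4-one F4. Chelation-selective demethylation of the peri 5-methoxy group with AlCl3 in MeCN at 0 °C, the standard selective cleavage in polymethoxyflavonoids, then comes back to the route at 16.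

Further compounds
F1 | step 6 | racemic 2-[2,5-bis(benzyloxy)-4-methoxyphenyl]-5,6,7-trimethoxy-2,3-dihydro-4H-chromen-4-one | COc1cc(OCc2ccccc2)c(C3Oc4cc(OC)c(OC)c(OC)c4C(=O)C3)cc1OCc1ccccc1
F2 | step 6 | (2R,4R)-2-[2,5-bis(benzyloxy)-4-methoxyphenyl]-5,6,7-trimethoxy-3,4-dihydro-2H-chromen-4-ol | COc1cc(OCc2ccccc2)c([C@@H]3Oc4cc(OC)c(OC)c(OC)c4[C@H](O)C3)cc1OCc1ccccc1
F3 | step 5 | 1,4-bis(benzyloxy)-2-ethynyl-5-methoxybenzene | COc1cc(OCc2ccccc2)c(C#C)cc1OCc1ccccc1
F4 | step 9 | (2R,3R)-2-(2,5-dihydroxy-4-methoxyphenyl)-3,5,6,7-tetramethoxy-2,3-dihydro-4H-chromen-4-one | COc1cc(O)c([C@H]2Oc3cc(OC)c(OC)c(OC)c3C(=O)[C@@H]2OC)cc1O
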